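**Retrosynthetic overview**
- Lutein (1) and two molecules of α-linolenic acid (2) are joined through the two ester C–O bonds; these are the only disconnections.
- 1 supplies the all-E C40 polyene and the three stereocentres (3R,3′R,6′R); 2 supplies the three Z-alkenes of each chain.
- No ring is formed in the route: the β-ring and the ε-ring are bought intact in 1.
- Forward: one flask, a dicarbonate-fuelled DMAP acyl relay (proposed new use), no protecting groups, giving the target (8).

Assumption: crystalline marigold lutein (all-E, 3R,3′R,6′R, ≥95 %, zeaxanthin-depleted) and α-linolenic acid (≥98 %) count as cheap commercial materials; the target SMILES is read as all-E (3R,3′R,6′R)-lutein bis[(9Z,12Z,15Z)-octadeca-9,12,15-trienoate].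

**Step 1**
Reactants: 1 lutein ((3R,3′R,6′R)-β,ε-carotene-3,3′-diol, all-E); 2 α-linolenic acid ((9Z,12Z,15Z)-octadeca-9,12,15-trienoic acid)
Product: 8 lutein di-α-linolenate (target), via α-linolenoyl tert-butyl carbonate 3 (not isolated), via α-linolenic anhydride 4 (not isolated), via N-α-linolenoyl-DMAP-ium tert-butyl carbonate 5 (not isolated), via lutein 3-mono-α-linolenate 6 (not isolated), via lutein 3′-mono-α-linolenate 7 (not isolated)
Conditions: 2 (2.4 equiv), Boc2O (2.2 equiv), DMAP (0.2 equiv), BHT (1 mol %), THF, Ar, dark, 25 °C, 30 min; then 1 (1.0 equiv), 25 °C, 16 h; Et3N-deactivated silica, then crystallisation (acetone/EtOH, −20 °C)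
Reagents that add atoms: di-tert-butyl dicarbonate (Boc2O), CC(C)(C)OC(=O)OC(=O)OC(C)(C)C (atoms only in intermediates 3 and 5, none in 8); DMAP, CN(C)c1ccncc1 (atoms only in intermediate 5, none in 8)
Why: Proposed new method: a dicarbonate-fuelled anhydride-relay double O-acylation in which Boc2O turns 2 into mixed anhydride 3 (and anhydride 4), DMAP attacks the less hindered acyl carbonyl to give acylpyridinium 5, and 5 acylates the C3 and C3′ carbinols of 1 through monoesters 6 and 7 while the expelled tert-butyl carbonate collapses to tBuOH and CO2 and any carboxylate released from 4 is re-activated by Boc2O, so that the medium stays free of strong acid and strong base (no ionisation of the allylic C3′–O bond, no ε→β double-bond shift), no bond to C3, C3′ or C6′ is broken (3R,3′R,6′R carried over from 1) and the E-polyene and Z-trienes are untouched; the closest known reaction type is the DMAP/dicarbonate (Steglich–Yamaguchi-type mixed-anhydride) esterification of simple alcohols, which has not been shown on a carotenoid diol, on an ionisation-prone allylic carotenol, or with a skipped-polyene acid as near-stoichiometric partner and the diol as limiting reagent.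

**Compound list**
1 | lutein, (3R,3′R,6′R)-β,ε-carotene-3,3′-diol, all-E | O[C@@H]1CC(C)=C(/C=C/C(C)=C/C=C/C(C)=C/C=C/C=C(C)/C=C/C=C(C)/C=C/[C@H]2C(C)=C[C@H](O)CC2(C)C)C(C)(C)C1 | starting material
2 | α-linolenic acid, (9Z,12Z,15Z)-octadeca-9,12,15-trienoic acid | CC/C=C\C/C=C\C/C=C\CCCCCCCC(=O)O | starting material
3 | α-linolenoyl tert-butyl carbonate (mixed carbonic anhydride) | CC/C=C\C/C=C\C/C=C\CCCCCCCC(=O)OC(=O)OC(C)(C)C | intermediate
4 | α-linolenic anhydride | CC/C=C\C/C=C\C/C=C\CCCCCCCC(=O)OC(=O)CCCCCCC/C=C\C/C=C\C/C=C\CC | intermediate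
5 | N-(α-linolenoyl)-4-(dimethylamino)pyridinium tert-butyl carbonate | CC/C=C\C/C=C\C/C=C\CCCCCCCC(=O)[n+]1ccc(N(C)C)cc1.CC(C)(C)OC(=O)[O-] | intermediate
6 | lutein 3-mono-α-linolenate (β-ring ester, 3′-OH free; 3R,3′R,6′R) | CC/C=C\C/C=C\C/C=C\CCCCCCCC(=O)O[C@@H]1CC(C)=C(/C=C/C(C)=C/C=C/C(C)=C/C=C/C=C(C)/C=C/C=C(C)/C=C/[C@H]2C(C)=C[C@H](O)CC2(C)C)C(C)(C)C1 | intermediate
7 | lutein 3′-mono-α-linolenate (ε-ring ester, 3-OH free; 3R,3′R,6′R) | O[C@@H]1CC(C)=C(/C=C/C(C)=C/C=C/C(C)=C/C=C/C=C(C)/C=C/C=C(C)/C=C/[C@H]2C(C)=C[C@H](OC(=O)CCCCCCC/C=C\C/C=C\C/C=C\CC)CC2(C)C)C(C)(C)C1 | intermediate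
8 | lutein di-α-linolenate, (3R,3′R,6′R)-β,ε-carotene-3,3′-diyl bis[(9Z,12Z,15Z)-octadeca-9,12,15-trienoate], all-E | CC/C=C\C/C=C\C/C=C\CCCCCCCC(=O)O[C@@H]1CC(C)=C(/C=C/C(C)=C/C=C/C(C)=C/C=C/C=C(C)/C=C/C=C(C)/C=C/[C@H]2C(C)=C[C@H](OC(=O)CCCCCCC/C=C\C/C=C\C/C=C\CC)CC2(C)C)C(C)(C)C1 | target

**Total step count:** 1. **Longest linear sequence:** 1 step.

**Steps most likely to fail:** the route has a single step, so the list holds one entry instead of three.

Step 1 (the proposed new step) can fail in four ways:
- Boc transfer to the carbinols of 1 (O-Boc capping) may compete with acyl transfer.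
- Some of 3 may leak to tert-butyl α-linolenate.
- The second acylation may stall at monoesters 6 and 7.
- The polyene may drift E/Z or autoxidise if light or air gets in.

The fallback uses known chemistry and changes the approach from in-flask dehydrative coupling to a pre-formed acyl chloride. It sets out from 2 and comes back to the route at 8. Acid 2 is treated with oxalyl chloride and catalytic DMF in CH2Cl2 (0 °C to rt) to give α-linolenoyl chloride F1. After evaporation of volatiles, F1 (2.5 equiv) is added to 1 in CH2Cl2/pyridine with catalytic DMAP at 0 °C to rt, under Ar in the dark. This is the classical acyl chloride/pyridine acylation used for xanthophyll diesters and gives 8 directly with the same retention at C3, C3′ and C6′.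

**Further compounds**
F1 | step 1 | α-linolenoyl chloride, (9Z,12Z,15Z)-octadeca-9,12,15-trienoyl chloride | CC/C=C\C/C=C\C/C=C\CCCCCCCC(=O)Cl
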